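**Retrosynthetic overview**
1. Only ring C (the dihydropyran) is built; the arene, the cyclobutane and the nine-membered ring are bought. Caryophyllane numbering is used: C-4 is the methyl-bearing alkene carbon, C-5 the alkene CH, C-1' the benzylic carbon.
2. C-1'–phenyl bond, made first: 2,4,6-triformylphloroglucinol 1 + PhMgBr 2 ⇐ benzhydrol 3. One of three equivalent formyl groups becomes C-1'; the other two remain as the formyl groups of the target.
3. C-5–C-1' and C-4–O bonds, made last and together (ring C): 3 (− H2O) + (−)-β-caryophyllene 4 ⇐ o-quinone methide 5 + 4 ⇐ target 6. This is an oxa-[4+2] cycloaddition at the endocyclic E-alkene, mirroring the presumed biogenesis.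
4. Stereochemistry: C-1 and C-9 come with 4; C-4 and C-5 from suprafacial addition to the exposed alkene face; C-1' from the methide face left open by a chiral phosphoric acid.

Assumption: the SMILES is read literally as the (1R,4R,5S,9S,1'S) adduct of natural (−)-β-caryophyllene (H-1' cis to H-5, phenyl syn to the C-4 methyl), and (R)-3,3'-bis(2,4,6-triisopropylphenyl)-1,1'-binaphthyl-2,2'-diyl hydrogen phosphate is taken as the antipode that shields the Re face of C-1' of the bound o-quinone methide; if the first run shows the opposite sense, the (S) antipode is used in the same step.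

Step 1
Reactants: 1 2,4,6-triformylphloroglucinol (2,4,6-trihydroxybenzene-1,3,5-tricarbaldehyde); 2 phenylmagnesium bromide
Product: 3 2,4,6-trihydroxy-5-[hydroxy(phenyl)methyl]benzene-1,3-dicarbaldehyde (racemic benzhydrol)
Conditions: PhMgBr (4.1 equiv), THF (0.05 M), −40 → 0 °C; then AcOH (4.2 equiv), −40 °C; cold extractive work-up, used crude
Reagents that add atoms: phenylmagnesium bromide (compound 2), Br[Mg]c1ccccc1
Why: Grignard 1,2-addition to an aldehyde: three equivalents of 2 only deprotonate the three acidic phenols, the magnesium phenoxide chelates and activates an ortho formyl group (as in additions to salicylaldehyde magnesium salts), and the fourth equivalent adds once because the resulting tetra-anionic arene is too electron-rich for a second addition at or below 0 °C; the carbinol centre is formed racemic and becomes planar in step 2.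

Step 2
Reactants: 3 2,4,6-trihydroxy-5-[hydroxy(phenyl)methyl]benzene-1,3-dicarbaldehyde; 4 (−)-β-caryophyllene [(1R,4E,9S)-4,11,11-trimethyl-8-methylidenebicyclo[7.2.0]undec-4-ene]
Product: 6 target CNP0253700.3 [(1R,4R,5S,9S,1'S) chroman adduct], via o-quinone methide 5 (not isolated)
Conditions: 4 (2 equiv), (R)-3,3'-bis(2,4,6-triisopropylphenyl)-1,1'-binaphthyl-2,2'-diyl hydrogen phosphate (C50H57O4P, 10 mol%), 4 Å MS, PhMe (0.05 M), −20 °C → rt; chromatography, then preparative HPLC
Reagents that add atoms: none
Why: Proposed new method: the phosphoric acid ionises the benzylic C–OH of 3 (a vinylogous hemiacetal flanked by two phenols) and stays hydrogen-bonded to the carbonyl oxygen of the (E)-o-quinone methide 5, which undergoes an inverse-electron-demand oxa-[4+2] cycloaddition (hetero-Diels–Alder) with the strained endocyclic E-alkene of 4 rather than the unstrained exocyclic one; addition is suprafacial on the exposed face of the dominant βα/ββ conformers (the face peracids use to give natural caryophyllene oxide), with O going to the more substituted C-4 and C-1' to C-5, which sets 4R,5S with CH3 and H-5 trans, while the triisopropylphenyl wall of the catalyst blocks the Re face of C-1' so the alkene bonds to its Si face (arene core over the C-4 methyl side) and sets 1'S; C-1 and C-9 are carried unchanged from 4, and the non-polar solvent and low temperature disfavour the stepwise cationic pathway that leads to transannular cyclisation; the closest known reaction types are the uncatalysed thermal o-quinone methide/caryophyllene cycloaddition and chiral Brønsted acid-catalysed [4+2] reactions of o-quinone methides from o-hydroxybenzyl alcohols with unactivated alkenes by activation of the electrophile alone.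

**Compound list**
1 | 2,4,6-triformylphloroglucinol (2,4,6-trihydroxybenzene-1,3,5-tricarbaldehyde) | O=Cc1c(O)c(C=O)c(O)c(C=O)c1O | starting material
2 | phenylmagnesium bromide | Br[Mg]c1ccccc1 | starting material
3 | 2,4,6-trihydroxy-5-[hydroxy(phenyl)methyl]benzene-1,3-dicarbaldehyde (racemic) | O=Cc1c(O)c(C=O)c(O)c(C(O)c2ccccc2)c1O | intermediate
4 | (−)-β-caryophyllene, (1R,4E,9S)-4,11,11-trimethyl-8-methylidenebicyclo[7.2.0]undec-4-ene | C=C1CC/C=C(\C)CC[C@@H]2[C@@H]1CC2(C)C | starting material
5 | (E)-5-benzylidene-2,4-dihydroxy-6-oxocyclohexa-1,3-diene-1,3-dicarbaldehyde (o-quinone methide, phenyl anti to the ring carbonyl; not isolated) | O=CC1=C(O)C(C=O)=C(O)/C(=C\c2ccccc2)C1=O | intermediate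
6 | CNP0253700.3: (1R,4R,5S,9S,1'S) adduct; 4-phenyl-5,7-dihydroxy-6,8-diformylchroman whose O-1 is bonded to caryophyllane C-4 (bearing CH3) and whose C-4 (= C-1') is bonded to caryophyllane C-5; CH3 trans to H-5, H-5 cis to H-1', exocyclic C-8 methylene and trans-fused gem-dimethylcyclobutane intact | C=C1CC[C@H]2[C@@H](c3ccccc3)c3c(O)c(C=O)c(O)c(C=O)c3O[C@]2(C)CC[C@@H]2[C@@H]1CC2(C)C | target

Total step count: 2
Longest linear sequence: 2 steps (1 → 3 → 6; 4 enters in step 2)

**Steps most likely to fail** (the route has only two steps, so both are ranked, most doubtful first; there is no third step)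

Step 2. Three things can go wrong. The uncatalysed cycloaddition is expected to favour the C-1' epimer (arene core over the H-5 side), so the catalyst must override an intrinsic steric bias. An uncatalysed background reaction would erode that control. Any acid can trigger transannular cyclisation of 4 or stepwise cationic trapping; minor 4,5-diepi adducts from the αα conformer are also expected.
Fallback, setting out from 3 and returning at 6: 3 is condensed with phenylboronic acid (PhB(OH)2, PhMe, 4 Å MS, rt) to the cyclic boronate 5,7-dihydroxy-2,4-diphenyl-4H-1,3,2-benzodioxaborin-6,8-dicarbaldehyde F1, a storable, acid-free precursor of 5. Heating F1 with 4 (3 equiv) in PhMe at 90–110 °C extrudes the boron unit and releases 5 with no Brønsted acid present. Trapping under thermal substrate control gives 6 together with its C-1' epimer F2, and 6 is isolated by preparative HPLC.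

Step 1. The magnesium tris-phenoxide of 1 may be too insoluble or too deactivated to add 2, or may add it twice. The free benzhydrol 3 may also lose water or benzaldehyde on work-up.
Fallback, setting out from 1 and returning at 3: 1 is persilylated (TBSOTf, 2,6-lutidine, CH2Cl2, 0 °C) to 2,4,6-tris(tert-butyldimethylsilyloxy)benzene-1,3,5-tricarbaldehyde F3, a neutral and soluble electrophile. F3 is treated with 2 (0.95 equiv, THF, −78 °C; AcOH quench at −78 °C) to give the mono-carbinol 2,4,6-tris(tert-butyldimethylsilyloxy)-5-[hydroxy(phenyl)methyl]benzene-1,3-dicarbaldehyde F4. Buffered fluoride (TBAF, AcOH, THF, 0 °C) removes the three silyl groups and delivers 3 under near-neutral conditions.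

**Further compounds**
F1 | step 2 | 5,7-dihydroxy-2,4-diphenyl-4H-1,3,2-benzodioxaborin-6,8-dicarbaldehyde (racemic) | O=Cc1c(O)c(C=O)c2OB(c3ccccc3)OC(c3ccccc3)c2c1O
F2 | step 2 | C-1' epimer of 6, (1R,4R,5S,9S,1'R) | C=C1CC[C@H]2[C@H](c3ccccc3)c3c(O)c(C=O)c(O)c(C=O)c3O[C@]2(C)CC[C@@H]2[C@@H]1CC2(C)C
F3 | step 1 | 2,4,6-tris(tert-butyldimethylsilyloxy)benzene-1,3,5-tricarbaldehyde | O=Cc1c(O[Si](C)(C)C(C)(C)C)c(C=O)c(O[Si](C)(C)C(C)(C)C)c(C=O)c1O[Si](C)(C)C(C)(C)C
F4 | step 1 | 2,4,6-tris(tert-butyldimethylsilyloxy)-5-[hydroxy(phenyl)methyl]benzene-1,3-dicarbaldehyde (racemic) | O=Cc1c(O[Si](C)(C)C(C)(C)C)c(C=O)c(O[Si](C)(C)C(C)(C)C)c(C(O)c2ccccc2)c1O[Si](C)(C)C(C)(C)C
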